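**Retrosynthetic overview**
- Target 10 is cut back at the C3 formyl group (Vilsmeier formylation with POBr3/DMF) to 2,5,6-tribromo-1-methylindole 8.
- The route rests on the N1–C2(Br) unit of the pyrrole ring: the C2 bromine next to N1 is what remains when the aniline nitrogen displaces one halogen of an ortho CH=CBr2 group. Indole 8 is therefore cut at N1–C2 to the N-methyl-2-(2,2-dibromovinyl)aniline 7.
- Aniline 7 comes from 3,4-dibromobenzaldehyde 1 by nitration ortho to the formyl group, Ramirez olefination with CBr4 (3), tin(II) reduction and mono-N-methylation.
- The benzene ring is bought; the pyrrole ring is the only ring formed (step 5).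

Key step: step 5

Remark: the target has no stereocentre and is achiral, so no enantiomer has to be selected and the route needs no stereocontrol.

**Step 1**
Reactants: 1 3,4-dibromobenzaldehyde
Product: 2 4,5-dibromo-2-nitrobenzaldehyde
Conditions: fuming HNO3, conc. H2SO4, 0 → 10 °C
Reagents that add atoms: nitric acid, O[N+](=O)[O-]
Why: Electrophilic aromatic nitration with mixed acid should place the nitro group at C6 (ortho to the formyl group), because C6 is para to the C3 bromine and is the position at which analogous 3-halo- and 3,4-dihalobenzaldehydes nitrate, whereas C5 is only ortho to a bromine and C2 is flanked by two substituents.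

**Step 2**
Reactants: 2 4,5-dibromo-2-nitrobenzaldehyde; 3 carbon tetrabromide
Product: 4 1,2-dibromo-4-(2,2-dibromovinyl)-5-nitrobenzene
Conditions: PPh3 (4 equiv), CBr4 (2 equiv), CH2Cl2, 0 °C
Reagents that add atoms: none
Why: Ramirez dibromo-olefination (first stage of the Corey–Fuchs sequence), in which Ph3P=CBr2 formed from CBr4 and PPh3 undergoes a Wittig reaction with the electron-poor aldehyde while the nitro group and the aryl bromides stay inert at 0 °C.

**Step 3**
Reactants: 4 1,2-dibromo-4-(2,2-dibromovinyl)-5-nitrobenzene
Product: 5 4,5-dibromo-2-(2,2-dibromovinyl)aniline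
Conditions: SnCl2·2H2O (5 equiv), EtOH, 75 °C; aq. NaHCO3 work-up
Reagents that add atoms: none
Why: Tin(II) chloride reduction of the nitroarene to the aniline is a chemoselective electron-transfer reduction that should leave the aryl and vinylic C–Br bonds and the alkene untouched, unlike catalytic hydrogenation.

**Step 4**
Reactants: 5 4,5-dibromo-2-(2,2-dibromovinyl)aniline
Product: 7 4,5-dibromo-2-(2,2-dibromovinyl)-N-methylaniline, via benzotriazol-1-ylmethyl aminal 6 (not isolated)
Conditions: 1H-benzotriazole (1.05 equiv), 37% aq. CH2O (1.05 equiv), EtOH, rt; concentrate; then NaBH4 (2 equiv), THF, 65 °C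
Reagents that add atoms: formaldehyde, C=O
Why: Katritzky benzotriazole-assisted mono-N-methylation, in which Mannich-type condensation of the aniline with formaldehyde and benzotriazole gives aminal 6, which ionises to the N-aryl methyleneiminium ion that borohydride reduces, so that exactly one methyl group is introduced under mild, halogen-tolerant conditions.

**Step 5**
Reactants: 7 4,5-dibromo-2-(2,2-dibromovinyl)-N-methylaniline
Product: 8 2,5,6-tribromo-1-methyl-1H-indole
Conditions: Pd(PtBu3)2 (5 mol %), K3PO4 (2 equiv), degassed PhMe (dilute), 100 °C
Reagents that add atoms: none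
Why: Pd(0) inserts into a vinylic C–Br bond of the gem-dibromoalkene, the tethered N-methylamine binds palladium and is deprotonated by phosphate to give a six-membered aza-palladacycle, and C–N reductive elimination forms N1–C2 with the second vinylic bromine left in place as the C2 bromine. The closest known reaction type is the Pd/P(tBu)3-catalysed intramolecular Buchwald–Hartwig-type vinylic amination of ortho-(gem-dibromovinyl)anilines to 2-bromoindoles. The five-membered pyrrole ring is closed in a formal 5-endo-trig sense at the CBr2 carbon, which is feasible because the bond is made by reductive elimination from the palladacycle and not by direct nucleophilic attack. No stereocentre is created, so no stereocontrol element is needed. The step needs chemoselectivity for the dibromoalkene over the two aryl C–Br bonds: gem-dibromoalkenes undergo oxidative addition faster than bromoarenes, the ring bromides sit on an amine-enriched ring, and amination through the palladacycle is intramolecular whereas any aryl amination would be intermolecular. Over-reaction at C2 should be held back because the bulky P(tBu)3 makes oxidative addition into the hindered 2-bromoindole reversible and because no N–H nucleophile remains once the ring is closed.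

**Step 6**
Reactants: 8 2,5,6-tribromo-1-methyl-1H-indole
Product: 10 2,5,6-tribromo-1-methyl-1H-indole-3-carbaldehyde, via C3 iminium bromide 9 (not isolated)
Conditions: POBr3 (1.5 equiv), DMF (3 equiv), ClCH2CH2Cl, 0 → 70 °C; then aq. NaOAc, rt
Reagents that add atoms: N,N-dimethylformamide, CN(C)C=O; water, O
Why: Vilsmeier–Haack formylation, in which the bromomethyleneiminium ion from POBr3 and DMF attacks C3, the only free and most nucleophilic pyrrole carbon, to give iminium salt 9 that mild acetate hydrolysis converts to the aldehyde, while bromide as the only halide present excludes Br/Cl exchange at the activated C2 position.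

**Compound list**
1 | 3,4-dibromobenzaldehyde | O=Cc1ccc(Br)c(Br)c1 | starting material
2 | 4,5-dibromo-2-nitrobenzaldehyde | O=Cc1cc(Br)c(Br)cc1[N+](=O)[O-] | intermediate
3 | carbon tetrabromide | BrC(Br)(Br)Br | starting material
4 | 1,2-dibromo-4-(2,2-dibromovinyl)-5-nitrobenzene | O=[N+]([O-])c1cc(Br)c(Br)cc1C=C(Br)Br | intermediate
5 | 4,5-dibromo-2-(2,2-dibromovinyl)aniline | Nc1cc(Br)c(Br)cc1C=C(Br)Br | intermediate
6 | N-(1H-benzotriazol-1-ylmethyl)-4,5-dibromo-2-(2,2-dibromovinyl)aniline | BrC(Br)=Cc1cc(Br)c(Br)cc1NCn1nnc2ccccc21 | intermediate
7 | 4,5-dibromo-2-(2,2-dibromovinyl)-N-methylaniline | CNc1cc(Br)c(Br)cc1C=C(Br)Br | intermediate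
8 | 2,5,6-tribromo-1-methyl-1H-indole | Cn1c(Br)cc2cc(Br)c(Br)cc21 | intermediate
9 | N-[(2,5,6-tribromo-1-methyl-1H-indol-3-yl)methylidene]-N-methylmethanaminium bromide | C[N+](C)=Cc1c(Br)n(C)c2cc(Br)c(Br)cc12.[Br-] | intermediate
10 | 2,5,6-tribromo-1-methyl-1H-indole-3-carbaldehyde | Cn1c(Br)c(C=O)c2cc(Br)c(Br)cc21 | target

**Total step count:** 6
**Longest linear sequence:** 6 steps (1 → 2 → 4 → 5 → 7 → 8 → 10)

**Steps most likely to fail**

1. Step 5 (key step). Palladium may insert into the aryl C–Br bonds in competition with the dibromoalkene, leading to intermolecular N-arylation, oligomers or hydrodebromination, or the product may couple further at C2. The fallback is a metal-free closure of the same N1–C2 bond. It sets out from aniline 5, which with MsCl in pyridine at 0 °C should give N-[4,5-dibromo-2-(2,2-dibromovinyl)phenyl]methanesulfonamide F1. Treating F1 with Cs2CO3 in DMF at 80 °C should cyclise the sulfonamide anion onto the dibromoalkene to give 2,5,6-tribromo-1-(methylsulfonyl)-1H-indole F2, with no catalyst able to touch the aryl bromides. Cleavage of the mesyl group with KOH in MeOH/THF at rt should give 2,5,6-tribromo-1H-indole F3, and NaH/MeI in DMF at 0 °C methylates it. The fallback comes back to the route at compound 8.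

2. Step 1. Nitration may be poorly regioselective (attack at C5, meta to the formyl group, competing with C6), and the formyl group may be oxidised by nitric acid. The fallback sets out from aldehyde 1 and swaps the meta-directing formyl group for an ortho/para-directing acetoxymethyl group, so that this group and the C3 bromine direct to the same carbon. NaBH4 in MeOH at 0 °C should give (3,4-dibromophenyl)methanol F4, and Ac2O/pyridine/DMAP gives 3,4-dibromobenzyl acetate F5. Nitration with fuming HNO3/H2SO4 at 0 °C should then give 4,5-dibromo-2-nitrobenzyl acetate F6. K2CO3 in MeOH frees (4,5-dibromo-2-nitrophenyl)methanol F7, and MnO2 in CH2Cl2 oxidises it to the aldehyde. The fallback comes back to the route at compound 2.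

3. Step 6. Electrophilic attack on the tribrominated, deactivated indole may be sluggish, and forcing it may cost the labile C2 halogen. The fallback sets out from indole 8 and moves the C–C bond formation to an activated methylene group. Hydrolysis of the 2-bromoindole with TFA/H2O at 60 °C (C3 protonation, addition of water at C2, loss of HBr), followed by NaHCO3 work-up, should give 5,6-dibromo-1-methylindolin-2-one F8. With POBr3/DMF in refluxing CHCl3, F8 should undergo Vilsmeier haloformylation: condensation at the C3 methylene and conversion of the lactam carbonyl into the C2 bromide. This regenerates iminium salt 9, and aqueous NaOAc hydrolysis brings the route back at compound 10.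

**Further compounds**
F1 | step 5 | N-[4,5-dibromo-2-(2,2-dibromovinyl)phenyl]methanesulfonamide | CS(=O)(=O)Nc1cc(Br)c(Br)cc1C=C(Br)Br
F2 | step 5 | 2,5,6-tribromo-1-(methylsulfonyl)-1H-indole | CS(=O)(=O)n1c(Br)cc2cc(Br)c(Br)cc21
F3 | step 5 | 2,5,6-tribromo-1H-indole | Brc1cc2cc(Br)c(Br)cc2[nH]1
F4 | step 1 | (3,4-dibromophenyl)methanol | OCc1ccc(Br)c(Br)c1
F5 | step 1 | 3,4-dibromobenzyl acetate | CC(=O)OCc1ccc(Br)c(Br)c1
F6 | step 1 | 4,5-dibromo-2-nitrobenzyl acetate | CC(=O)OCc1cc(Br)c(Br)cc1[N+](=O)[O-]
F7 | step 1 | (4,5-dibromo-2-nitrophenyl)methanol | OCc1cc(Br)c(Br)cc1[N+](=O)[O-]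
F8 | step 6 | 5,6-dibromo-1-methylindolin-2-one | CN1C(=O)Cc2cc(Br)c(Br)cc21
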